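**Assumption:** intact prostaglandins such as PGF2α are not counted as starting materials, while the commercial (−)-Corey lactone benzoate is; the C15 carbinol and the lactol carbon are deliberately carried as mixtures and written without descriptors.

## Retrosynthetic overview

1. The 15-ketone comes from chemoselective allylic oxidation (DDQ) of the C15 carbinol of a PGF2α/15-epi-PGF2α mixture, so C15 never needs stereocontrol.
2. The (5Z)-alkene comes from a Wittig reaction of a lactol with the ylide of (4-carboxybutyl)triphenylphosphonium bromide.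
3. The lactol triol comes from one-pot i-Bu2AlH reduction of the ketone, γ-lactone and benzoate of the Corey enone.
4. The (13E)-enone comes from Horner–Wadsworth–Emmons reaction of the Corey aldehyde with dimethyl (2-oxoheptyl)phosphonate; the aldehyde comes from oxidation of (−)-Corey lactone benzoate.
5. No ring is built: the cyclopentane with C8, C9, C11 and C12 set is bought in 1; its fused γ-lactone is reduced to the lactol (step 3) and opened (step 4).

## Route

Step 1
Reactants: 1 (−)-Corey lactone benzoate (primary alcohol)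
Product: 2 Corey aldehyde benzoate
Conditions: Dess–Martin periodinane (1.2 equiv), NaHCO3, CH2Cl2, 0 °C → rt, 1 h; aq. Na2S2O3/NaHCO3 work-up; used crude at once
Reagents that add atoms: none
Why: Dess–Martin oxidation under buffered, non-basic conditions stops at the aldehyde and avoids β-elimination of benzoate and epimerisation at C12; no stereocentre is formed.

Step 2
Reactants: 2 Corey aldehyde benzoate; 3 dimethyl (2-oxoheptyl)phosphonate
Product: 5 Corey enone benzoate, via sodium phosphonate carbanion 4 (not isolated)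
Conditions: 3 (1.2 equiv), NaH (1.1 equiv), THF, 0 °C, 30 min; then 2, 0 °C → rt, 1 h; aq. NH4Cl
Reagents that add atoms: none
Why: Horner–Wadsworth–Emmons olefination, in which the stabilised β-ketophosphonate anion collapses to the (13E)-enone and is too weakly basic to disturb C12 or the β-benzoate.

Step 3
Reactants: 5 Corey enone benzoate
Product: 6 lactol triol (C15 epimers; both anomers)
Conditions: i-Bu2AlH (6 equiv, 1 M in toluene), CH2Cl2, −78 °C, 2 h; MeOH at −78 °C, then aq. potassium sodium tartrate (KNaC4H4O6), rt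
Reagents that add atoms: none
Why: DIBAL hydride reduction needing no selectivity between the three carbonyls: 1,2-reduction of the enone (C15 epimers, irrelevant because C15 is re-oxidised in step 5), lactone-to-lactol reduction that halts at the tetrahedral aluminium alkoxide at −78 °C, and reductive cleavage of the benzoate; the four ring stereocentres are untouched.

Step 4
Reactants: 6 lactol triol; 7 (4-carboxybutyl)triphenylphosphonium bromide
Product: 10 PGF2α/15-epi-PGF2α mixture, via potassium carboxylate ylide 8 (not isolated), via open-chain hydroxy aldehyde 9 (not isolated)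
Conditions: 7 (4 equiv), KOt-Bu (8 equiv), THF, 0 °C, 30 min; then 6 in THF, 0 °C → rt, 2 h; aq. citric acid to pH 4, EtOAc extraction
Reagents that add atoms: none
Why: Wittig olefination of the ring-opened lactol by a non-stabilised ylide gives the (5Z)-alkene under kinetic control (cis-oxaphosphetane), with excess ylide and base carrying the free hydroxyls and the acid as potassium salts; no sp3 stereocentre changes.

Step 5
Reactants: 10 PGF2α/15-epi-PGF2α mixture
Product: 11 15-keto-PGF2α
Conditions: DDQ (2 equiv), 1,4-dioxane, rt → 45 °C, 16 h; filter, silica gel chromatography (EtOAc/hexane/AcOH)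
Reagents that add atoms: none
Why: Chemoselective allylic oxidation (DDQ dehydrogenation), since hydride abstraction is feasible only at the allylic C15 carbinol; both epimers converge on one enone while the 9- and 11-carbinols, the (5Z)-alkene and the acid are untouched.

## Compound list

1 | (−)-Corey lactone benzoate, (3aR,4S,5R,6aS)-4-(hydroxymethyl)-2-oxohexahydro-2H-cyclopenta[b]furan-5-yl benzoate | OC[C@@H]1[C@@H](CC(=O)O2)[C@@H]2C[C@H]1OC(=O)c1ccccc1 | starting material
2 | Corey aldehyde benzoate, (3aR,4R,5R,6aS)-4-formyl-2-oxohexahydro-2H-cyclopenta[b]furan-5-yl benzoate | O=C[C@@H]1[C@@H](CC(=O)O2)[C@@H]2C[C@H]1OC(=O)c1ccccc1 | intermediate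
3 | dimethyl (2-oxoheptyl)phosphonate | CCCCCC(=O)CP(=O)(OC)OC | starting material
4 | sodium 1-(dimethoxyphosphoryl)-2-oxoheptan-1-ide (sodium salt of 3, formed in the flask) | [Na+].CCCCCC(=O)[CH-]P(=O)(OC)OC | intermediate
5 | Corey enone benzoate, (3aR,4R,5R,6aS)-2-oxo-4-[(1E)-3-oxooct-1-en-1-yl]hexahydro-2H-cyclopenta[b]furan-5-yl benzoate | CCCCCC(=O)/C=C/[C@@H]1[C@@H](CC(=O)O2)[C@@H]2C[C@H]1OC(=O)c1ccccc1 | intermediate
6 | lactol triol, (3aR,4R,5R,6aS)-4-[(1E)-3-hydroxyoct-1-en-1-yl]hexahydro-2H-cyclopenta[b]furan-2,5-diol, both C15 epimers and both anomers | CCCCCC(O)/C=C/[C@@H]1[C@@H](CC(O)O2)[C@@H]2C[C@H]1O | intermediate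
7 | (4-carboxybutyl)triphenylphosphonium bromide | OC(=O)CCCC[P+](c1ccccc1)(c1ccccc1)c1ccccc1.[Br-] | starting material
8 | potassium 5-(triphenylphosphoranylidene)pentanoate (ylide from 7, formed in the flask) | [K+].[O-]C(=O)CCCC=P(c1ccccc1)(c1ccccc1)c1ccccc1 | intermediate
9 | 2-[(1R,2R,3R,5S)-3,5-dihydroxy-2-[(1E)-3-hydroxyoct-1-en-1-yl]cyclopentyl]acetaldehyde (open form of 6, C15 epimers) | CCCCCC(O)/C=C/[C@@H]1[C@@H](CC=O)[C@@H](O)C[C@H]1O | intermediate
10 | PGF2α and 15-epi-PGF2α, (5Z)-7-[(1R,2R,3R,5S)-3,5-dihydroxy-2-[(1E)-3-hydroxyoct-1-en-1-yl]cyclopentyl]hept-5-enoic acid, C15 epimers | CCCCCC(O)/C=C/[C@@H]1[C@@H](C/C=C\CCCC(=O)O)[C@@H](O)C[C@H]1O | intermediate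
11 | 15-keto-PGF2α, (5Z)-7-[(1R,2R,3R,5S)-3,5-dihydroxy-2-[(1E)-3-oxooct-1-en-1-yl]cyclopentyl]hept-5-enoic acid | CCCCCC(=O)/C=C/[C@@H]1[C@@H](C/C=C\CCCC(=O)O)[C@@H](O)C[C@H]1O | target

## Totals and risks

Total step count: 5. Longest linear sequence: 5 steps (1 → 2 → 5 → 6 → 10 → 11).

**Step 3 (one-pot triple reduction).** The risks are over-reduction of the lactol to the ring-opened diol and incomplete benzoate cleavage. The fallback sets out from 5 and comes back at 6, doing the three jobs one at a time. Luche reduction (NaBH4, CeCl3·7H2O, MeOH, −20 °C) gives the allylic alcohol benzoate F1. Methanolysis (K2CO3, MeOH, rt) removes the benzoate, which is safe once the enone is gone, and gives the diol lactone F2. i-Bu2AlH (3.5 equiv, THF, −78 °C) then has only the lactone left to reduce and delivers 6.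

**Step 4 (Wittig on the unprotected lactol).** The risks are a sluggish, poorly soluble polyanion and difficult removal of Ph3PO and of a few percent of the (5E)-isomer from a very polar acid. The fallback sets out from 5 and comes back at 10, carrying the hydroxyls protected. Compound 5 is taken as above through the allylic alcohol benzoate F1 to the diol lactone F2. Silylation (TBSCl, imidazole, DMF) gives the bis-TBS lactone F3. i-Bu2AlH (1.2 equiv, toluene, −78 °C) gives the bis-TBS lactol F4. Wittig reaction with ylide 8 (from 7 and KOt-Bu, THF) gives the 11,15-bis-TBS acid F5, which is lipophilic and can be chromatographed. Desilylation (HF·pyridine, THF, 0 °C → rt) returns 10.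

**Step 5 (chemoselective DDQ oxidation).** The risks are slow or incomplete conversion, partial oxidation of the ring carbinols under forcing conditions, and separation from the hydroquinone. The fallback sets out from 10 and comes back at 11, replacing reagent selectivity by temporary protection. The cis-9,11-diol is tied up with butylboronic acid (1.1 equiv, CH2Cl2, 4 Å molecular sieves, rt) as the cyclic 9,11-butylboronate F6. The only remaining carbinol (C15) is oxidised with Dess–Martin periodinane (CH2Cl2, 0 °C) to the 15-keto boronate F7. Stirring in aqueous methanol hydrolyses the boronate and gives 11.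

## Further compounds

F1 | step 3 | (3aR,4R,5R,6aS)-4-[(1E)-3-hydroxyoct-1-en-1-yl]-2-oxohexahydro-2H-cyclopenta[b]furan-5-yl benzoate, C15 epimers | CCCCCC(O)/C=C/[C@@H]1[C@@H](CC(=O)O2)[C@@H]2C[C@H]1OC(=O)c1ccccc1
F2 | step 3 | (3aR,4R,5R,6aS)-5-hydroxy-4-[(1E)-3-hydroxyoct-1-en-1-yl]hexahydro-2H-cyclopenta[b]furan-2-one, C15 epimers | CCCCCC(O)/C=C/[C@@H]1[C@@H](CC(=O)O2)[C@@H]2C[C@H]1O
F3 | step 4 | bis-TBS ether of F2, (3aR,4R,5R,6aS)-5-(tert-butyldimethylsilyloxy)-4-[(1E)-3-(tert-butyldimethylsilyloxy)oct-1-en-1-yl]hexahydro-2H-cyclopenta[b]furan-2-one, C15 epimers | CCCCCC(O[Si](C)(C)C(C)(C)C)/C=C/[C@@H]1[C@@H](CC(=O)O2)[C@@H]2C[C@H]1O[Si](C)(C)C(C)(C)C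
F4 | step 4 | bis-TBS lactol, (3aR,4R,5R,6aS)-5-(tert-butyldimethylsilyloxy)-4-[(1E)-3-(tert-butyldimethylsilyloxy)oct-1-en-1-yl]hexahydro-2H-cyclopenta[b]furan-2-ol, C15 epimers and anomers | CCCCCC(O[Si](C)(C)C(C)(C)C)/C=C/[C@@H]1[C@@H](CC(O)O2)[C@@H]2C[C@H]1O[Si](C)(C)C(C)(C)C
F5 | step 4 | 11,15-bis-O-TBS-PGF2α, C15 epimers | CCCCCC(O[Si](C)(C)C(C)(C)C)/C=C/[C@@H]1[C@@H](C/C=C\CCCC(=O)O)[C@@H](O)C[C@H]1O[Si](C)(C)C(C)(C)C
F6 | step 5 | PGF2α 9,11-O-butylboronate (cyclic boronic ester), C15 epimers | CCCCCC(O)/C=C/[C@@H]1[C@@H](C/C=C\CCCC(=O)O)[C@@H](O2)C[C@H]1OB2CCCC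
F7 | step 5 | 15-keto-PGF2α 9,11-O-butylboronate (cyclic boronic ester) | CCCCCC(=O)/C=C/[C@@H]1[C@@H](C/C=C\CCCC(=O)O)[C@@H](O2)C[C@H]1OB2CCCC
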